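At 1.00 min the north-west run, with 3 equiv of salt in the second phase, has made 10.8 % product, and the north-east run, with 0.75 equiv, has made 9.5 %, which is more product but not in step with the salt.

| flask | starting material | salt in the second phase | protic impurity | spent carrier | remark | volume of the second phase over the first |
|---|---|---|---|---|---|---|
| north-east | 1 M | 0.75 equiv | 0.10 M | 10 mol% | run made earlier |  |
| north-west | 1 M | 3 equiv | 0.10 M | 10 mol% | run made earlier |  |
| north | 1 M | 1.5 equiv | 0.20 M | 10 mol% | run made earlier |  |
| flask | 1.0 M | 1.50 equiv | 0.100 M | 10 mol% |  | 1.0 |

- north-east (time / min: product / %, starting material / %): 0.500: 5.8, 89.0; 1.00: 9.5, 82.7; 1.50: 13.9, 78.0; 2.00: 15.7, 74.2; 2.50: 19.1, 71.5; 3.00: 22.5, 68.7; 4.00: 27.1, 62.8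
- north-west (time / min: product / %, starting material / %): 0.250: 2.2, 94.1; 0.417: 4.7, 90.7; 0.667: 7.7, 85.8; 1.00: 10.8, 81.5; 1.50: 15.2, 75.4; 2.50: 23.3, 66.0; 4.00: 34.8, 55.4
- north (time / min: product / %, starting material / %): 0.667: 8.0, 81.0; 1.33: 13.1, 70.9; 2.00: 17.3, 63.6; 3.00: 23.2, 56.6; 4.00: 28.1, 51.5

(readings scatter by 0.5 percentage points)

- charges count per volume of the first phase; a concentration in a rate is the amount of a species over the volume of its own phase; every rate counts per litre of the first phase
- the earlier runs hold the two phases in the same ratio of volumes as the flask asked about
- no earlier run changes the charge of spent carrier; that part of a forecast is a guess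

- apparent order in salt in the second phase when 10 % of the starting material are converted (percent change of the rate of making product for one percent more salt in the second phase charged)
- apparent order in spent carrier when 10 % of the starting material are converted (percent change of the rate of making product for one percent more spent carrier charged)

1. The bench rule of thumb takes the organic step as the rate-limiting step, so the rate is zero order in salt and first order in carrier.

2. The two runs share the same protic impurity, 0.10 M. Their product ratio of 1.14 over a salt ratio of 4.00 reads as an order in salt of 0.0925, a reading from the product made up to 1.00 min, not from a rate at the asked conversion. The flask's 1.50 equiv is the geometric mean of the two charges. With 0.5 percentage points on each reading, the second digit is loose.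

3. We suppose that exchange with the salt holds the carrier between its spent form and an active form, with active over spent following the salt. With starting material and the salt released by the exchange held fixed, the rate then follows the active fraction, and the order in salt equals the spent fraction of the carrier charge, the spent share.

4. The rule of thumb ends where the spent share reaches 0.5, the crossing at which the carrier stands evenly between its two forms and the order in salt lies midway between zero and one. Our reading lies below it, so we commit to 0.0925 in salt. For carrier we keep first order, a guess, as no run varies that charge.

5. The forecast gave 0.15 in salt and 0.9 in spent carrier, reasoning: “The carrier is therefore about 90 % active”.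

6. The flask gives 0.11 in salt and 0.92 in spent carrier.

    spent carrier + salt in the second phase ⇌ fresh carrier + spent salt in the second phase (K = 0.910, k = 0.770 L mol⁻¹ s⁻¹)
    starting material + fresh carrier → product + spent carrier (k = 0.0220 L mol⁻¹ s⁻¹)
    starting material + protic impurity → quenched substrate (k = 0.0280 L mol⁻¹ s⁻¹)

7. Spent carrier in the flask is 12.4 % of the catalyst after 0.600 min, a little past the 0.449 min of the asked conversion, beside the spent share of 0.0925 that we read from the two earlier runs. Fresh carrier at 53.8 % of the catalyst after 12.2 min in the flask gives a spent share of 46.2 %, still under the crossing. After 60.0 min spent carrier stands at 63.2 %.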